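Ring B of the target (the six-membered carbocycle made of the geranyl-bearing quaternary carbon, the ketone carbon, the prenyl-bearing olefinic carbon, the enol-ether carbon and the two carbinol carbons) is a dearomatized 2-alkoxy-6-hydroxy-5-geranyl-3-prenyl-1,4-benzoquinone; rings A, C and D come from it and (E)-β-ocimene by Diels–Alder and Prins/etherification. The route rests on assembling this ring by a Danheiser benzannulation: a 3-ethoxy-2-prenylcyclobutenone and a geranyl-substituted siloxyalkyne merge thermally, joining the future ketone carbon to the prenyl-bearing carbon and the geranyl-bearing carbon to the adjacent carbinol carbon, with every substituent placed regiospecifically. The precursors are a cyclobutenone and an alkyne.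

Key step: step 6

Remarks on the chemistry
- Ring letters: A = cyclohexene ring, B = cyclohexenone ring, C = cyclopentane ring, D = 2,2-dimethyldihydrofuran ring.
- Assumption: the sense of induction of the chiral titanium binaphtholate on quinone 19 cannot be derived from close models. The (S)-ligand is written; the (R)-ligand is used instead if a first run shows the opposite sense, and nothing else changes.
- Ethoxyethyne (hexane solution), ethynylmagnesium bromide (THF solution) and (E)-β-ocimene are taken as commercial; material enriched in the E isomer suffices, because the Z isomer is a poor diene.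

Step 1
Reactants: 1 ethoxyethyne; 2 1-bromo-3-methylbut-2-ene (prenyl bromide)
Product: 3 1-ethoxy-5-methylhex-4-en-1-yne
Conditions: n-BuLi, THF, −78 °C; then 2, DMPU, −78 °C → rt
Reagents that add atoms: none
Why: SN2 alkylation of lithium ethoxyacetylide at the primary allylic bromide (acetylide alkylation) should give the ynol ether; no stereocenter is formed.

Step 2
Reactants: 3 1-ethoxy-5-methylhex-4-en-1-yne; 4 trichloroacetyl chloride
Product: 6 4,4-dichloro-3-ethoxy-2-(3-methylbut-2-en-1-yl)cyclobut-2-en-1-one, via dichloroketene 5 (not isolated)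
Conditions: Zn–Cu couple, Et2O, 0 °C → rt, slow addition of 4
Reagents that add atoms: none
Why: Ketene–alkyne [2+2] cycloaddition: dichloroketene should add to the electron-rich ynol ether much faster than to the trisubstituted alkene, its carbonyl carbon bonding to the alkyne carbon remote from oxygen, which fixes the 2-prenyl-3-ethoxy pattern.

Step 3
Reactants: 6 4,4-dichloro-3-ethoxy-2-(3-methylbut-2-en-1-yl)cyclobut-2-en-1-one
Product: 7 3-ethoxy-2-(3-methylbut-2-en-1-yl)cyclobut-2-en-1-one
Conditions: Zn dust, AcOH, TMEDA, EtOH, 0 °C → rt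
Reagents that add atoms: none
Why: Reductive dehalogenation of the α,α-dichloro ketone through the zinc enolate should remove both chlorines and leave the vinylogous ester and the alkene untouched.

Step 4
Reactants: 8 geranyl bromide, (2E)-1-bromo-3,7-dimethylocta-2,6-diene; 9 ethynylmagnesium bromide
Product: 10 (4E)-5,9-dimethyldeca-4,8-dien-1-yne
Conditions: CuCl (5 mol %), THF, 0 → 40 °C, 9 in excess
Reagents that add atoms: none
Why: Copper-catalysed coupling of an alkynyl Grignard reagent with a primary allylic bromide should occur at the unhindered terminus (SN2) and keep the E olefin of the geranyl unit.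

Step 5
Reactants: 10 (4E)-5,9-dimethyldeca-4,8-dien-1-yne
Product: 12 {[(4E)-5,9-dimethyldeca-4,8-dien-1-yn-1-yl]oxy}tri(propan-2-yl)silane, via lithium ynolate 11 (not isolated)
Conditions: n-BuLi, THF, −78 °C; LiOOt-Bu (from t-BuOOH and LiN(SiMe3)2), −78 → 0 °C; i-Pr3SiOTf, −78 °C
Reagents that add atoms: tert-butyl hydroperoxide CC(C)(C)OO; triisopropylsilyl triflate CC(C)[Si](C(C)C)(C(C)C)OS(=O)(=O)C(F)(F)F
Why: Oxidation of the lithium acetylide by lithium tert-butyl peroxide (acetylide-to-ynolate oxygen transfer) should give the ynolate, which the bulky silyl triflate traps on oxygen to give the siloxyalkyne.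

Step 6
Reactants: 7 3-ethoxy-2-(3-methylbut-2-en-1-yl)cyclobut-2-en-1-one; 12 {[(4E)-5,9-dimethyldeca-4,8-dien-1-yn-1-yl]oxy}tri(propan-2-yl)silane
Product: 17 5-ethoxy-2-[(2E)-3,7-dimethylocta-2,6-dien-1-yl]-4-(3-methylbut-2-en-1-yl)-3-{[tri(propan-2-yl)silyl]oxy}phenol, via vinylketene 13 (not isolated), via vinylcyclobutenone 14 (not isolated), via dienylketene 15 (not isolated), via cyclohexadienone 16 (not isolated)
Conditions: toluene, 80 °C then 110 °C, sealed tube, 12 (1.3 equiv)
Reagents that add atoms: none
Why: Heat opens cyclobutenone 7 by 4π-electrocyclic ring opening to vinylketene 13, whose ketene C=C bond undergoes [2+2] cycloaddition with the siloxyalkyne to give 14; a second 4π-opening gives dienylketene 15, 6π-electrocyclization gives cyclohexadienone 16 and tautomerization gives phenol 17. The closest known reaction type is the Danheiser benzannulation of 3-alkoxy-2-alkylcyclobutenones with siloxyalkynes. Ring B is closed as a benzene ring by the 6π-electrocyclic closure of the dienylketene (ketene carbon onto the terminal CH2), after a transient four-membered ring has been closed by the [2+2] cycloaddition and reopened. No stereocenter survives the step: the quaternary carbon of 14 is racemic and is flattened on aromatization. The selectivity needed is the orientation of the ketene/ynol ether union, secured by polarization: the electrophilic ketene carbonyl carbon bonds to the alkyne carbon remote from oxygen (geranyl-bearing) and the prenyl-bearing ketene α-carbon to the siloxy-bearing carbon. This places geranyl between hydroxyl and silyloxy and prenyl between silyloxy and ethoxy; in net terms the alkyne is inserted into the C1–C2 bond of the cyclobutenone, so only these two new σ-bonds result.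

Step 7
Reactants: 17 5-ethoxy-2-[(2E)-3,7-dimethylocta-2,6-dien-1-yl]-4-(3-methylbut-2-en-1-yl)-3-{[tri(propan-2-yl)silyl]oxy}phenol
Product: 19 2-ethoxy-6-hydroxy-5-[(2E)-3,7-dimethylocta-2,6-dien-1-yl]-3-(3-methylbut-2-en-1-yl)cyclohexa-2,5-diene-1,4-dione, via resorcinol 18 (not isolated)
Conditions: Bu4NF, AcOH, THF, 0 °C; then K2[ON(SO3)2], aq KH2PO4, acetone, 0 °C → rt
Reagents that add atoms: potassium nitrosodisulfonate [K+].[K+].[O]N(S(=O)(=O)[O-])S(=O)(=O)[O-]
Why: Fluoride should cleave the aryl silyl ether, and the Teuber oxidation then introduces oxygen at the only unsubstituted ring carbon, which is para to the liberated hydroxyl and ortho to the other, so both possible phenoxyl radicals converge on the same hydroxy-para-quinone.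

Step 8
Reactants: 19 2-ethoxy-6-hydroxy-5-[(2E)-3,7-dimethylocta-2,6-dien-1-yl]-3-(3-methylbut-2-en-1-yl)cyclohexa-2,5-diene-1,4-dione; 20 (3E)-3,7-dimethylocta-1,3,6-triene, (E)-β-ocimene
Product: 21 (4aR,8S,8aR)-2-ethoxy-4a-[(2E)-3,7-dimethylocta-2,6-dien-1-yl]-8a-hydroxy-7-methyl-3,8-bis(3-methylbut-2-en-1-yl)-4a,5,8,8a-tetrahydronaphthalene-1,4-dione
Conditions: (S)-1,1'-bi-2-naphthol/TiCl2(Oi-Pr)2 (1:1, 30 mol %), 4 Å molecular sieves, CH2Cl2, −20 → 0 °C, 20 (3 equiv)
Reagents that add atoms: none
Why: Asymmetric Diels–Alder reaction in which chelation of the C1 carbonyl and the C6 oxygen of 19 to the chiral titanium binaphtholate should activate the C5=C6 bond (the titanium-bound oxygen donates less than the free ethoxy group on C2=C3); the unsubstituted diene terminus bonds to C5, β to the chelated carbonyl, and the substituted terminus to C6; endo addition of the E diene places H-8 cis to the 8a-hydroxyl and the geranyl group cis to that hydroxyl; the binaphthol ligand selects the quinone face, setting 4aR, 8S and 8aR.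

Step 9
Reactants: 21 (4aR,8S,8aR)-2-ethoxy-4a-[(2E)-3,7-dimethylocta-2,6-dien-1-yl]-8a-hydroxy-7-methyl-3,8-bis(3-methylbut-2-en-1-yl)-4a,5,8,8a-tetrahydronaphthalene-1,4-dione
Product: 22 the target CNP0323114.1
Conditions: MeAlCl2 (2.5 equiv), CH2Cl2, −78 → −20 °C; aq potassium sodium tartrate
Reagents that add atoms: none
Why: Prins cyclization with dealkylative cycloetherification: the aluminium alkoxide formed at the 8a-hydroxyl chelates and activates the C1 ketone, and the side-chain trisubstituted alkene on C8 attacks it to close ring C, cis-fused by the three-atom tether, so the new hydroxyl is cis to the 8a-hydroxyl; the tertiary cation is captured by the adjacent enol-ether oxygen to close ring D (only the epimer with the cation over the enol ether can close, the other can revert) and chloride removes the ethyl group from the oxonium ion.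

Compound list
1 | ethoxyethyne | C#COCC | starting material
2 | 1-bromo-3-methylbut-2-ene (prenyl bromide) | CC(C)=CCBr | starting material
3 | 1-ethoxy-5-methylhex-4-en-1-yne | CCOC#CCC=C(C)C | intermediate
4 | trichloroacetyl chloride | ClC(=O)C(Cl)(Cl)Cl | starting material
5 | dichloroketene | ClC(Cl)=C=O | intermediate (not isolated)
6 | 4,4-dichloro-3-ethoxy-2-(3-methylbut-2-en-1-yl)cyclobut-2-en-1-one | CCOC1=C(CC=C(C)C)C(=O)C1(Cl)Cl | intermediate
7 | 3-ethoxy-2-(3-methylbut-2-en-1-yl)cyclobut-2-en-1-one | CCOC1=C(CC=C(C)C)C(=O)C1 | intermediate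
8 | geranyl bromide, (2E)-1-bromo-3,7-dimethylocta-2,6-diene | CC(C)=CCC/C(C)=C/CBr | starting material
9 | ethynylmagnesium bromide | C#C[Mg]Br | starting material
10 | (4E)-5,9-dimethyldeca-4,8-dien-1-yne | CC(C)=CCC/C(C)=C/CC#C | intermediate
11 | lithium (4E)-5,9-dimethyldeca-4,8-dien-1-yn-1-olate (ynolate) | CC(C)=CCC/C(C)=C/CC#C[O-].[Li+] | intermediate (not isolated)
12 | {[(4E)-5,9-dimethyldeca-4,8-dien-1-yn-1-yl]oxy}tri(propan-2-yl)silane | CC(C)=CCC/C(C)=C/CC#CO[Si](C(C)C)(C(C)C)C(C)C | intermediate
13 | 3-ethoxy-2-(3-methylbut-2-en-1-yl)buta-1,3-dien-1-one (vinylketene) | CCOC(=C)C(CC=C(C)C)=C=O | intermediate (not isolated)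
14 | 2-geranyl-4-(1-ethoxyethenyl)-4-(3-methylbut-2-en-1-yl)-3-(triisopropylsilyloxy)cyclobut-2-en-1-one, racemic at C4 | CC(C)=CCC/C(C)=C/CC1=C(O[Si](C(C)C)(C(C)C)C(C)C)C(CC=C(C)C)(C(=C)OCC)C1=O | intermediate (not isolated)
15 | (3E)-5-ethoxy-2-geranyl-4-(3-methylbut-2-en-1-yl)-3-(triisopropylsilyloxy)hexa-1,3,5-trien-1-one (dienylketene, ketene carbon cis to the ethoxyvinyl group) | CC(C)=CCC/C(C)=C/CC(=C=O)/C(O[Si](C(C)C)(C(C)C)C(C)C)=C(\C(=C)OCC)CC=C(C)C | intermediate (not isolated)
16 | 5-ethoxy-2-geranyl-4-(3-methylbut-2-en-1-yl)-3-(triisopropylsilyloxy)cyclohexa-2,4-dien-1-one | CC(C)=CCC/C(C)=C/CC1=C(O[Si](C(C)C)(C(C)C)C(C)C)C(CC=C(C)C)=C(OCC)CC1=O | intermediate (not isolated)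
17 | 5-ethoxy-2-[(2E)-3,7-dimethylocta-2,6-dien-1-yl]-4-(3-methylbut-2-en-1-yl)-3-{[tri(propan-2-yl)silyl]oxy}phenol | CC(C)=CCC/C(C)=C/Cc1c(O)cc(OCC)c(CC=C(C)C)c1O[Si](C(C)C)(C(C)C)C(C)C | intermediate
18 | 5-ethoxy-2-[(2E)-3,7-dimethylocta-2,6-dien-1-yl]-4-(3-methylbut-2-en-1-yl)benzene-1,3-diol | CC(C)=CCC/C(C)=C/Cc1c(O)cc(OCC)c(CC=C(C)C)c1O | intermediate (not isolated)
19 | 2-ethoxy-6-hydroxy-5-[(2E)-3,7-dimethylocta-2,6-dien-1-yl]-3-(3-methylbut-2-en-1-yl)cyclohexa-2,5-diene-1,4-dione | CC(C)=CCC/C(C)=C/CC1=C(O)C(=O)C(OCC)=C(CC=C(C)C)C1=O | intermediate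
20 | (3E)-3,7-dimethylocta-1,3,6-triene, (E)-β-ocimene | C=C/C(C)=C/CC=C(C)C | starting material
21 | (4aR,8S,8aR)-2-ethoxy-4a-[(2E)-3,7-dimethylocta-2,6-dien-1-yl]-8a-hydroxy-7-methyl-3,8-bis(3-methylbut-2-en-1-yl)-4a,5,8,8a-tetrahydronaphthalene-1,4-dione (cis-fused; geranyl, 8a-OH and H-8 on one face) | CC(C)=CCC/C(C)=C/C[C@]12CC=C(C)[C@H](CC=C(C)C)[C@]2(O)C(=O)C(OCC)=C(CC=C(C)C)C1=O | intermediate
22 | target CNP0323114.1: all-cis-fused A/B/C/D tetracycle; R at the geranyl-bearing quaternary carbon, R at both carbinol carbons, S at both ring-fusion methines | CC(C)=CCC/C(C)=C/C[C@]12CC=C(C)[C@@H]3C[C@@H]4C(C)(C)OC(=C(CC=C(C)C)C1=O)[C@]4(O)[C@@]32O | target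

Total step count: 9. Longest linear sequence: 7 steps (steps 1, 2, 3, 6, 7, 8, 9).

Steps most likely to fail

1. Step 8. The tetrasubstituted, donor-substituted C5=C6 bond may add the diene too slowly. Lewis-acid-induced cyclization of the hydroxyl onto the geranyl chain, addition at the ethoxy-bearing bond or poor facial discrimination could then take over. The fallback sets out from 19 and returns at 21. Acylation with (2S)-2-acetoxypropanoyl chloride (pyridine, CH2Cl2, 0 °C) should give the (2S)-2-acetoxypropanoate of quinone 19 F1, whose acyloxy-bearing C5=C6 bond is the more electron-poor one and which has no free hydroxyl. Uncatalysed Diels–Alder reaction with 20 under high pressure (about 12 kbar, CH2Cl2, rt) should give the endo adducts as two diastereomers with the same orientation, since the C1 carbonyl remains the stronger acceptor. The (4aR,8S,8aR) adduct ester, the (2S)-2-acetoxypropanoate of 21 at O-8a F2, is separated by chromatography, and methanolysis (K2CO3, MeOH, 0 °C) returns 21.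

2. Step 9. After the Prins closure the tertiary cation may lose a proton or revert instead of being captured with loss of the ethyl group, and Lewis-acid-induced cyclization of the polyene side chains may compete. The fallback sets out from 21 and returns at 22. Mild hydrolysis of the vinylogous ethyl ester (2 M HCl, THF, rt) should give the free enol (4aR,8S,8aR)-4a-geranyl-2,8a-dihydroxy-7-methyl-3,8-bis(3-methylbut-2-en-1-yl)-4a,5,8,8a-tetrahydronaphthalene-1,4-dione F3. Treatment with MeAlCl2 (3 equiv, CH2Cl2, −78 → 0 °C) then lets the Prins cation be captured directly by the enol oxygen, so no dealkylation is needed.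

3. Step 6. At 80 °C the vinylketene may be consumed by the product phenol (aryl ester formation) or by oligomerization faster than the alkyne captures it, or the sequence may stall before the last electrocyclization. The fallback sets out from 2 (12 is used unchanged) and returns at 17 through 13; the same two bonds still form in one operation. Alkylation of the lithium enolate of N-methoxy-N-methylacetamide (LiN(i-Pr)2, THF, −78 °C) with 2 should give N-methoxy-N,5-dimethylhex-4-enamide F4. 1-Ethoxyvinyllithium converts it into 2-ethoxy-7-methylocta-1,6-dien-3-one F5. Trifluoroacetylation (LiN(SiMe3)2, CF3CO2CH2CF3) gives 2-ethoxy-7-methyl-4-(trifluoroacetyl)octa-1,6-dien-3-one F6, and diazo transfer (MsN3, Et3N, MeCN) gives 4-diazo-2-ethoxy-7-methylocta-1,6-dien-3-one F7. Irradiation (300 nm, 1,2-dichloroethane, rt) in the presence of 12 triggers a photochemical Wolff rearrangement to vinylketene 13 at room temperature; the cascade then continues as in step 6 and is completed by warming to 80 °C to give 17.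

Further compounds
F1 | step 8 | (2S)-2-acetoxypropanoate ester of hydroxyquinone 19 | CC(C)=CCC/C(C)=C/CC1=C(OC(=O)[C@H](C)OC(C)=O)C(=O)C(OCC)=C(CC=C(C)C)C1=O
F2 | step 8 | (4aR,8S,8aR) Diels–Alder adduct, (2S)-2-acetoxypropanoate ester of 21 at O-8a | CC(C)=CCC/C(C)=C/C[C@]12CC=C(C)[C@H](CC=C(C)C)[C@]2(OC(=O)[C@H](C)OC(C)=O)C(=O)C(OCC)=C(CC=C(C)C)C1=O
F3 | step 9 | (4aR,8S,8aR)-4a-geranyl-2,8a-dihydroxy-7-methyl-3,8-bis(3-methylbut-2-en-1-yl)-4a,5,8,8a-tetrahydronaphthalene-1,4-dione | CC(C)=CCC/C(C)=C/C[C@]12CC=C(C)[C@H](CC=C(C)C)[C@]2(O)C(=O)C(O)=C(CC=C(C)C)C1=O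
F4 | step 6 | N-methoxy-N,5-dimethylhex-4-enamide | CON(C)C(=O)CCC=C(C)C
F5 | step 6 | 2-ethoxy-7-methylocta-1,6-dien-3-one | CCOC(=C)C(=O)CCC=C(C)C
F6 | step 6 | 2-ethoxy-7-methyl-4-(trifluoroacetyl)octa-1,6-dien-3-one | CCOC(=C)C(=O)C(CC=C(C)C)C(=O)C(F)(F)F
F7 | step 6 | 4-diazo-2-ethoxy-7-methylocta-1,6-dien-3-one | CCOC(=C)C(=O)C(=[N+]=[N-])CC=C(C)C
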